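**Retrosynthetic overview**
1. Caespitol ⇐ O‑TBS caespitol ⇐ ring α‑epoxide: HBr opening, then chlorination of the trans‑diaxial bromohydrin with 1,2‑bromine migration (ring halogens last).
2. Bromo‑oxane (C–Br and gem‑dimethyl carbon) ⇐ vicinal bromo‑methylation of a cyclic methyl enol ether ⇐ δ‑lactone.
3. δ‑Lactone ⇐ Baeyer–Villiger ring expansion (quaternary carbon migrates C→O with retention; key step) of a 3‑silyloxy‑2,2‑disubstituted cyclopentanone ⇐ CBS desymmetrisation of the cyclopentane‑1,3‑dione.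
4. Dione ⇐ geminal acylation of (S)‑4‑acetyl‑1‑methylcyclohexene (aldol, then pinacol 4→5 ring expansion) ⇐ catalytic asymmetric Diels–Alder of isoprene and methyl vinyl ketone.
5. Ring order: cyclohexene → cyclopentanedione → lactone/oxane (5→6 ring expansion) → halogenated cyclohexane.

Assumption: 4 is commercial; its two Me3Si groups are protecting groups of cyclobut‑1‑ene‑1,2‑diol and are lost in step 2.

Locants C7–C11 and C1′–C6′ follow bisabolane numbering of the target: C7 and C11 are the oxane carbons next to O, C8 bears OH, C10 bears Br; C1′ is the ring carbon attached to C7, C4′ bears Cl, C5′ bears Br.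

**Step 1**
Reactants: 1 isoprene; 2 methyl vinyl ketone
Product: 3 (S)-1-(4-methylcyclohex-3-en-1-yl)ethan-1-one
Conditions: Corey cationic oxazaborolidine (o‑tolyl‑CBS·AlBr3, 5 mol%, antipode giving S), CH2Cl2, −78 °C
Reagents that add atoms: none
Why: Catalytic enantioselective Diels–Alder reaction in which the Lewis‑acid‑bound enone adds "para" to the isoprene methyl and the catalyst fixes C1′ as S.

**Step 2**
Reactants: 3 (S)-1-(4-methylcyclohex-3-en-1-yl)ethan-1-one; 4 1,2-bis(trimethylsilyloxy)cyclobut-1-ene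
Product: 6 2-methyl-2-[(1S)-4-methylcyclohex-3-en-1-yl]cyclopentane-1,3-dione, via bis-silyl cyclobutanone aldol adduct 5 (not isolated)
Conditions: 4 (2 equiv), BF3·OEt2, CH2Cl2, −78 °C; then H2O (1 equiv), more BF3·OEt2, −78 → 23 °C
Reagents that add atoms: none
Why: Kuwajima–Nakamura/Burnell geminal acylation, a Mukaiyama aldol followed by a pinacol 1,2‑acyl shift (cyclobutanone → cyclopentane‑1,3‑dione), makes the ketone carbon the quaternary C7; C1′ is not enolised at −78 °C and is not epimerisable afterwards.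

**Step 3**
Reactants: 6 2-methyl-2-[(1S)-4-methylcyclohex-3-en-1-yl]cyclopentane-1,3-dione
Product: 7 (2R,3R)-3-hydroxy-2-methyl-2-[(1S)-4-methylcyclohex-3-en-1-yl]cyclopentan-1-one
Conditions: (S)‑Me‑CBS (20 mol%), catecholborane (1.1 equiv), PhNEt2, PhMe, −60 °C; MeOH, aq NaHCO3
Reagents that add atoms: none
Why: CBS desymmetrising reduction of a 2,2‑disubstituted cyclopentane‑1,3‑dione, with hydride delivered anti to the bulky cyclohexenyl group (OH cis to it) and the catalyst choosing the carbonyl that gives the 3R carbinol, so C7 and C8 are set together.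

**Step 4**
Reactants: 7 (2R,3R)-3-hydroxy-2-methyl-2-[(1S)-4-methylcyclohex-3-en-1-yl]cyclopentan-1-one
Product: 8 (2R,3R)-3-[(tert-butyldimethylsilyl)oxy]-2-methyl-2-[(1S)-4-methylcyclohex-3-en-1-yl]cyclopentan-1-one
Conditions: TBSOTf, 2,6‑lutidine, CH2Cl2, 0 °C
Reagents that add atoms: tert‑butyldimethylsilyl triflate, CC(C)(C)[Si](C)(C)OS(=O)(=O)C(F)(F)F
Why: Silylation of the secondary alcohol blocks translactonisation and later competition of this OH; the α‑carbon is quaternary, so no β‑elimination is possible.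

**Step 5**
Reactants: 8 (2R,3R)-3-[(tert-butyldimethylsilyl)oxy]-2-methyl-2-[(1S)-4-methylcyclohex-3-en-1-yl]cyclopentan-1-one
Product: 9 (5R,6R)-5-[(tert-butyldimethylsilyl)oxy]-6-methyl-6-[(1S)-4-methylcyclohex-3-en-1-yl]oxan-2-one
Conditions: Me3SiOOSiMe3 (2 equiv), TMSOTf (10 mol%), CH2Cl2, −40 → 0 °C
Reagents that add atoms: bis(trimethylsilyl) peroxide, C[Si](C)(C)OO[Si](C)(C)C
Why: Baeyer–Villiger ring expansion in which the quaternary carbon migrates from C to O with retention, giving the C7–O bond as a single stereoisomer, under silyl‑peroxide conditions that do not epoxidise the ring alkene.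

**Step 6**
Reactants: 9 (5R,6R)-5-[(tert-butyldimethylsilyl)oxy]-6-methyl-6-[(1S)-4-methylcyclohex-3-en-1-yl]oxan-2-one
Product: 11 (2R,3R)-3-[(tert-butyldimethylsilyl)oxy]-2,6-dimethyl-2-[(1S)-4-methylcyclohex-3-en-1-yl]-3,4-dihydro-2H-pyran, via methyl lactol 10 (not isolated)
Conditions: MeLi (1.1 equiv), THF, −78 °C; AcOH; then PPTS (5 mol%), 4 Å MS, PhMe, 80 °C
Reagents that add atoms: methyllithium, [Li]C
Why: Single organolithium addition to the lactone (stable lactolate at −78 °C), then acid‑catalysed dehydration of the hemiketal to the more substituted endocyclic enol ether.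

**Step 7**
Reactants: 11 (2R,3R)-3-[(tert-butyldimethylsilyl)oxy]-2,6-dimethyl-2-[(1S)-4-methylcyclohex-3-en-1-yl]-3,4-dihydro-2H-pyran
Product: 13 (2R,3R,5R)-5-bromo-3-[(tert-butyldimethylsilyl)oxy]-2,6,6-trimethyl-2-[(1S)-4-methylcyclohex-3-en-1-yl]oxane, via anomeric dibromide 12 (not isolated)
Conditions: Br2 (1.0 equiv), CH2Cl2, −78 °C, 5 min; then AlMe3 (3 equiv), −78 → −30 °C
Reagents that add atoms: bromine, BrBr; trimethylaluminium, C[Al](C)C
Why: Proposed new method: vicinal bromo‑methylation of a cyclic 2‑methyl enol ether, in which Br2 attacks the nucleophilic β‑carbon C10 (far faster than the ring alkene) axially on the half‑chair with the C8 silyloxy group equatorial, so Br enters trans to OTBS (the other face is syn‑diaxial to OTBS), and AlMe3 then ionises the anomeric bromide and transfers methyl to the α‑bromo oxocarbenium ion to form the gem‑dimethyl ether carbon; the closest known reactions are haloglycosylation of glycals and AlMe3 C‑methylation of ketals and anomeric halides.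

**Step 8**
Reactants: 13 (2R,3R,5R)-5-bromo-3-[(tert-butyldimethylsilyl)oxy]-2,6,6-trimethyl-2-[(1S)-4-methylcyclohex-3-en-1-yl]oxane
Product: 14 (2R,3R,5R)-5-bromo-3-[(tert-butyldimethylsilyl)oxy]-2,6,6-trimethyl-2-[(1S,4S,6R)-1-methyl-7-oxabicyclo[4.1.0]heptan-4-yl]oxane (epoxide O anti to the oxanyl group)
Conditions: D‑fructose‑derived Shi ketone (30 mol%), Oxone, K2CO3, Bu4NHSO4, MeCN–DMM/borate buffer pH 10.5, 0 °C
Reagents that add atoms: potassium peroxymonosulfate (Oxone), [K+].[O-]S(=O)(=O)OO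
Why: Shi asymmetric epoxidation of the only remaining (trisubstituted) alkene; the spiro transition state, in the same sense as for (R,R)‑1‑phenylcyclohexene oxide, places the oxygen on the face anti to the C1′ substituent under catalyst control.

**Step 9**
Reactants: 14 (2R,3R,5R)-5-bromo-3-[(tert-butyldimethylsilyl)oxy]-2,6,6-trimethyl-2-[(1S,4S,6R)-1-methyl-7-oxabicyclo[4.1.0]heptan-4-yl]oxane
Product: 16 (2R,3R,5R)-5-bromo-2-[(1S,3S,4S)-3-bromo-4-chloro-4-methylcyclohexyl]-3-[(tert-butyldimethylsilyl)oxy]-2,6,6-trimethyloxane, via trans-diaxial bromohydrin 15 (not isolated)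
Conditions: pyridinium hydrobromide (1.0 equiv), CH2Cl2, −20 → 0 °C until 14 is consumed; then SOCl2 (1.5 equiv), 0 → 23 °C
Reagents that add atoms: pyridinium hydrobromide, [Br-].c1cc[nH+]cc1; thionyl chloride, O=S(Cl)Cl
Why: Fürst–Plattner and Markovnikov‑matched HBr opening gives the axial tertiary bromide anti to the axial secondary OH, and chlorosulfite ionisation with anchimeric assistance by that bromine (Winstein) gives the bromonium ion that chloride opens at the tertiary carbon, leaving Br at C5′ and Cl at C4′ trans‑diequatorial (1,2‑bromine shift).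

**Step 10**
Reactants: 16 (2R,3R,5R)-5-bromo-2-[(1S,3S,4S)-3-bromo-4-chloro-4-methylcyclohexyl]-3-[(tert-butyldimethylsilyl)oxy]-2,6,6-trimethyloxane
Product: 17 caespitol, (2R,3R,5R)-5-bromo-2-[(1S,3S,4S)-3-bromo-4-chloro-4-methylcyclohexyl]-2,6,6-trimethyloxan-3-ol
Conditions: HF·pyridine, THF–pyridine, 0 → 23 °C
Reagents that add atoms: none
Why: Fluoride‑mediated silyl ether cleavage under non‑basic conditions that leave the secondary bromides and the tertiary chloride untouched.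

**Compound list**
1 | isoprene (2-methylbuta-1,3-diene) | C=CC(C)=C | starting material
2 | methyl vinyl ketone (but-3-en-2-one) | CC(=O)C=C | starting material
3 | (S)-1-(4-methylcyclohex-3-en-1-yl)ethan-1-one | CC(=O)[C@H]1CCC(C)=CC1 | intermediate
4 | 1,2-bis(trimethylsilyloxy)cyclobut-1-ene | C[Si](C)(C)OC1=C(O[Si](C)(C)C)CC1 | starting material
5 | 2-(trimethylsilyloxy)-2-{1-[(1S)-4-methylcyclohex-3-en-1-yl]-1-(trimethylsilyloxy)ethyl}cyclobutan-1-one (diastereomer mixture at the two new centres) | CC(O[Si](C)(C)C)([C@H]1CCC(C)=CC1)C2(O[Si](C)(C)C)CCC2=O | intermediate (not isolated)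
6 | 2-methyl-2-[(1S)-4-methylcyclohex-3-en-1-yl]cyclopentane-1,3-dione | CC1([C@H]2CCC(C)=CC2)C(=O)CCC1=O | intermediate
7 | (2R,3R)-3-hydroxy-2-methyl-2-[(1S)-4-methylcyclohex-3-en-1-yl]cyclopentan-1-one | O=C1[C@](C)([C@H]2CCC(C)=CC2)[C@H](O)CC1 | intermediate
8 | (2R,3R)-3-[(tert-butyldimethylsilyl)oxy]-2-methyl-2-[(1S)-4-methylcyclohex-3-en-1-yl]cyclopentan-1-one | O=C1[C@](C)([C@H]2CCC(C)=CC2)[C@H](O[Si](C)(C)C(C)(C)C)CC1 | intermediate
9 | (5R,6R)-5-[(tert-butyldimethylsilyl)oxy]-6-methyl-6-[(1S)-4-methylcyclohex-3-en-1-yl]oxan-2-one | O=C1O[C@](C)([C@H]2CCC(C)=CC2)[C@H](O[Si](C)(C)C(C)(C)C)CC1 | intermediate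
10 | (5R,6R)-5-[(tert-butyldimethylsilyl)oxy]-2,6-dimethyl-6-[(1S)-4-methylcyclohex-3-en-1-yl]oxan-2-ol (anomer mixture) | CC1(O)O[C@](C)([C@H]2CCC(C)=CC2)[C@H](O[Si](C)(C)C(C)(C)C)CC1 | intermediate (not isolated)
11 | (2R,3R)-3-[(tert-butyldimethylsilyl)oxy]-2,6-dimethyl-2-[(1S)-4-methylcyclohex-3-en-1-yl]-3,4-dihydro-2H-pyran | CC1=CC[C@@H](O[Si](C)(C)C(C)(C)C)[C@@](C)([C@H]2CCC(C)=CC2)O1 | intermediate
12 | (2R,3R,5R)-5,6-dibromo-3-[(tert-butyldimethylsilyl)oxy]-2,6-dimethyl-2-[(1S)-4-methylcyclohex-3-en-1-yl]oxane (anomeric bromide, C6 unassigned) | CC1(Br)O[C@](C)([C@H]2CCC(C)=CC2)[C@H](O[Si](C)(C)C(C)(C)C)C[C@H]1Br | intermediate (not isolated)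
13 | (2R,3R,5R)-5-bromo-3-[(tert-butyldimethylsilyl)oxy]-2,6,6-trimethyl-2-[(1S)-4-methylcyclohex-3-en-1-yl]oxane | CC1(C)O[C@](C)([C@H]2CCC(C)=CC2)[C@H](O[Si](C)(C)C(C)(C)C)C[C@H]1Br | intermediate
14 | (2R,3R,5R)-5-bromo-3-[(tert-butyldimethylsilyl)oxy]-2,6,6-trimethyl-2-[(1S,4S,6R)-1-methyl-7-oxabicyclo[4.1.0]heptan-4-yl]oxane | CC1(C)O[C@](C)([C@H]2CC[C@]3(C)O[C@@H]3C2)[C@H](O[Si](C)(C)C(C)(C)C)C[C@H]1Br | intermediate
15 | (1R,2R,5S)-2-bromo-5-{(2R,3R,5R)-5-bromo-3-[(tert-butyldimethylsilyl)oxy]-2,6,6-trimethyloxan-2-yl}-2-methylcyclohexan-1-ol | CC1(C)O[C@](C)([C@H]2CC[C@@](C)(Br)[C@H](O)C2)[C@H](O[Si](C)(C)C(C)(C)C)C[C@H]1Br | intermediate (not isolated)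
16 | (2R,3R,5R)-5-bromo-2-[(1S,3S,4S)-3-bromo-4-chloro-4-methylcyclohexyl]-3-[(tert-butyldimethylsilyl)oxy]-2,6,6-trimethyloxane (O‑TBS caespitol) | CC1(C)O[C@](C)([C@H]2CC[C@](C)(Cl)[C@@H](Br)C2)[C@H](O[Si](C)(C)C(C)(C)C)C[C@H]1Br | intermediate
17 | caespitol, (2R,3R,5R)-5-bromo-2-[(1S,3S,4S)-3-bromo-4-chloro-4-methylcyclohexyl]-2,6,6-trimethyloxan-3-ol | CC1(C)O[C@](C)([C@H]2CC[C@](C)(Cl)[C@@H](Br)C2)[C@H](O)C[C@H]1Br | target

**Total step count:** 10. **Longest linear sequence:** 10 steps (fully linear from 1 and 2).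

**Steps most likely to fail**

Step 7 (the proposed bromo‑methylation). The risks are loss of HBr from the α‑bromo oxocarbenium ion and imperfect 1,3‑control at C10. The fallback uses only known chemistry and sets out from 11. NBS in wet THF at 0 °C (bromohydroxylation of the enol ether, same facial bias) gives the open‑chain bromo ketone (3R,5R,6R)-3-bromo-5-[(tert-butyldimethylsilyl)oxy]-6-hydroxy-6-[(1S)-4-methylcyclohex-3-en-1-yl]heptan-2-one F1, in equilibrium with its hemiketal. MeMgBr/CeCl3 at −78 °C adds to the ketone to give the bromo diol (3R,5R,6R)-3-bromo-5-[(tert-butyldimethylsilyl)oxy]-2-methyl-6-[(1S)-4-methylcyclohex-3-en-1-yl]heptane-2,6-diol F2. Catalytic CSA or BF3·OEt2 in CH2Cl2 then ionises the tertiary bromohydrin through its bromonium ion, and the C7 hydroxyl closes 6‑endo at the tertiary carbon with retention at C10. The fallback comes back to the route at 13.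

Step 8 (facial selectivity of the epoxidation on a 1‑methylcyclohexene with a remote stereocentre). The fallback sets out from 13. mCPBA/NaHCO3 in CH2Cl2 gives 14 together with the β‑epoxide diastereomer (2R,3R,5R)-5-bromo-3-[(tert-butyldimethylsilyl)oxy]-2,6,6-trimethyl-2-[(1R,4S,6S)-1-methyl-7-oxabicyclo[4.1.0]heptan-4-yl]oxane F3 in about a 1:1 ratio. Warming the mixture with pyrrolidine/water opens only F3, by trans‑diaxial attack at its secondary carbon (the kinetic separation known for the limonene oxides). This gives the amino alcohol (1R,2R,4S)-4-{(2R,3R,5R)-5-bromo-3-[(tert-butyldimethylsilyl)oxy]-2,6,6-trimethyloxan-2-yl}-1-methyl-2-(pyrrolidin-1-yl)cyclohexan-1-ol F4, which is removed by acid wash. The unreacted epoxide is recovered, and the fallback comes back at 14.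

Step 9 (chloride may open the bromonium ion at the secondary carbon, and any residual bromide gives dibromide). The fallback sets out from 13 and bypasses the epoxide. Direct anti bromochlorination with Bu4N+ BrCl2− in CH2Cl2 at −78 °C gives 16 together with the kinetically preferred trans‑diaxial diastereomer (2R,3R,5R)-5-bromo-2-[(1S,3R,4R)-3-bromo-4-chloro-4-methylcyclohexyl]-3-[(tert-butyldimethylsilyl)oxy]-2,6,6-trimethyloxane F5. 16 is expected to be the minor adduct and is separated by HPLC. The fallback comes back at 16.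

**Further compounds**
F1 | step 7 | (3R,5R,6R)-3-bromo-5-[(tert-butyldimethylsilyl)oxy]-6-hydroxy-6-[(1S)-4-methylcyclohex-3-en-1-yl]heptan-2-one | O[C@](C)([C@H]2CCC(C)=CC2)[C@H](O[Si](C)(C)C(C)(C)C)C[C@@H](Br)C(C)=O
F2 | step 7 | (3R,5R,6R)-3-bromo-5-[(tert-butyldimethylsilyl)oxy]-2-methyl-6-[(1S)-4-methylcyclohex-3-en-1-yl]heptane-2,6-diol | O[C@](C)([C@H]2CCC(C)=CC2)[C@H](O[Si](C)(C)C(C)(C)C)C[C@@H](Br)C(C)(C)O
F3 | step 8 | (2R,3R,5R)-5-bromo-3-[(tert-butyldimethylsilyl)oxy]-2,6,6-trimethyl-2-[(1R,4S,6S)-1-methyl-7-oxabicyclo[4.1.0]heptan-4-yl]oxane | CC1(C)O[C@](C)([C@H]2CC[C@@]3(C)O[C@H]3C2)[C@H](O[Si](C)(C)C(C)(C)C)C[C@H]1Br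
F4 | step 8 | (1R,2R,4S)-4-{(2R,3R,5R)-5-bromo-3-[(tert-butyldimethylsilyl)oxy]-2,6,6-trimethyloxan-2-yl}-1-methyl-2-(pyrrolidin-1-yl)cyclohexan-1-ol | CC1(C)O[C@](C)([C@H]2CC[C@@](C)(O)[C@H](N3CCCC3)C2)[C@H](O[Si](C)(C)C(C)(C)C)C[C@H]1Br
F5 | step 9 | (2R,3R,5R)-5-bromo-2-[(1S,3R,4R)-3-bromo-4-chloro-4-methylcyclohexyl]-3-[(tert-butyldimethylsilyl)oxy]-2,6,6-trimethyloxane | CC1(C)O[C@](C)([C@H]2CC[C@@](C)(Cl)[C@H](Br)C2)[C@H](O[Si](C)(C)C(C)(C)C)C[C@H]1Br
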